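**Retrosynthetic overview**
- The target ⇐ hydrogenolysis of the four benzyl ethers of the fully protected diester 10.
- 10 ⇐ two successive O-acylations of the symmetric hydroquinone 5: benzoyl first, then (R)-3-acetoxybutanoyl from the chiral-pool acid 7. The two esters sit on the former quinone oxygens, so they are para by construction.
- 5 ⇐ reduction of terphenylquinone 4 ⇐ double Suzuki–Miyaura coupling of dibromoquinone 2 with boronic acid 3.
- 2 ⇐ bromanil 1 + benzyl oxide (2,5-selective substitution).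
- No ring is formed: the central ring comes from bromanil and the two outer rings from 3, joined in one coupling step.

Assumption: simple reagents (benzyl alcohol, benzoyl chloride, acetyl chloride, oxalyl chloride, bases, catalysts) are not numbered; they stand under Conditions and, where they deliver atoms, under "Reagents that add atoms". The side-chain stereocenter is (R) as drawn.

**Step 1**
Reactants: 1 tetrabromo-1,4-benzoquinone (bromanil)
Product: 2 2,5-bis(benzyloxy)-3,6-dibromo-1,4-benzoquinone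
Conditions: BnOH (2.05 eq), NaH (2.05 eq), THF, 0 °C; then 1, THF, −40 → 0 °C
Reagents that add atoms: benzyl alcohol, OCc1ccccc1
Why: Addition–elimination (vinylogous acyl substitution) on the haloquinone, where the first benzyloxy group deactivates its own enone as a vinylogous ester so the second alkoxide enters at the para carbon to give the 2,5-dialkoxy-3,6-dibromo pattern.

**Step 2**
Reactants: 2 2,5-bis(benzyloxy)-3,6-dibromo-1,4-benzoquinone; 3 4-(benzyloxy)phenylboronic acid (2.6 eq)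
Product: 4 2,5-bis(benzyloxy)-3,6-bis[4-(benzyloxy)phenyl]-1,4-benzoquinone
Conditions: PdCl2(dppf) (10 mol %), K2CO3 (4 eq), 1,4-dioxane, 90 °C, Ar
Reagents that add atoms: none
Why: Double Suzuki–Miyaura coupling, in which the C–Br bonds of the alkoxybromoquinone act as vinylogous acyl bromides that add readily to zerovalent palladium, while anhydrous carbonate spares the benzyl vinylogous esters.

**Step 3**
Reactants: 4 2,5-bis(benzyloxy)-3,6-bis[4-(benzyloxy)phenyl]-1,4-benzoquinone
Product: 6 2,5-bis(benzyloxy)-3,6-bis[4-(benzyloxy)phenyl]-4-hydroxyphenyl benzoate, via hydroquinone 5 (not isolated)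
Conditions: Na2S2O4, EtOAc/H2O, rt; organic phase dried and concentrated under Ar; then BzCl (1.0 eq, slow addition), pyridine, DMAP (cat.), CH2Cl2, −20 °C → rt
Reagents that add atoms: benzoyl chloride, O=C(Cl)c1ccccc1
Why: Dithionite reduction gives the air-sensitive symmetric hydroquinone whose only free hydroxyls are the two para ones, and DMAP-catalysed acylation with one equivalent of benzoyl chloride gives the mono-benzoate statistically (about half at best), with unreacted 5 returning to 4 in air for recycling.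

**Step 4**
Reactants: 7 (R)-3-hydroxybutanoic acid
Product: 8 (R)-3-acetoxybutanoic acid
Conditions: AcCl (neat, 3 eq), 0 °C → rt; evaporate; H2O work-up
Reagents that add atoms: acetyl chloride, CC(=O)Cl
Why: O-acetylation of the secondary alcohol breaks no bond at the stereocenter, so the (R) configuration of the chiral-pool acid is carried through unchanged.

**Step 5**
Reactants: 6 2,5-bis(benzyloxy)-3,6-bis[4-(benzyloxy)phenyl]-4-hydroxyphenyl benzoate; 8 (R)-3-acetoxybutanoic acid (1.5 eq)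
Product: 10 4-(benzoyloxy)-2,5-bis(benzyloxy)-3,6-bis[4-(benzyloxy)phenyl]phenyl (R)-3-acetoxybutanoate, via (R)-3-acetoxybutanoyl chloride 9 (not isolated)
Conditions: 8, (COCl)2, DMF (cat.), CH2Cl2, 0 °C → rt, evaporate; then 6, pyridine, CH2Cl2, 0 °C → rt
Reagents that add atoms: none
Why: The acid chloride (Vilsmeier-type activation) acylates the remaining hindered phenol under pyridine catalysis, and the stereocenter, being β to the carbonyl, is untouched as long as the weak base and low temperature keep β-elimination of acetate down.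

**Step 6**
Reactants: 10 4-(benzoyloxy)-2,5-bis(benzyloxy)-3,6-bis[4-(benzyloxy)phenyl]phenyl (R)-3-acetoxybutanoate
Product: 11 target
Conditions: H2 (1 atm), 10% Pd/C, EtOAc/THF, rt; filtration and evaporation under Ar, no base
Reagents that add atoms: none
Why: Catalytic hydrogenolysis removes the four O-benzyl groups under neutral conditions that leave the aryl benzoate, the aryl alkanoate, the acetate and the stereocenter alone and give no base to trigger ortho acyl migration.

**Compound list**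
1 | tetrabromo-1,4-benzoquinone (bromanil) | O=C1C(Br)=C(Br)C(=O)C(Br)=C1Br | starting material
2 | 2,5-bis(benzyloxy)-3,6-dibromo-1,4-benzoquinone | O=C1C(OCc2ccccc2)=C(Br)C(=O)C(OCc2ccccc2)=C1Br | intermediate
3 | 4-(benzyloxy)phenylboronic acid | OB(O)c1ccc(OCc2ccccc2)cc1 | starting material
4 | 2,5-bis(benzyloxy)-3,6-bis[4-(benzyloxy)phenyl]-1,4-benzoquinone | O=C1C(OCc2ccccc2)=C(c2ccc(OCc3ccccc3)cc2)C(=O)C(OCc2ccccc2)=C1c1ccc(OCc2ccccc2)cc1 | intermediate
5 | 2,5-bis(benzyloxy)-3,6-bis[4-(benzyloxy)phenyl]benzene-1,4-diol (hydroquinone, not isolated) | Oc1c(OCc2ccccc2)c(-c2ccc(OCc3ccccc3)cc2)c(O)c(OCc2ccccc2)c1-c1ccc(OCc2ccccc2)cc1 | intermediate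
6 | 2,5-bis(benzyloxy)-3,6-bis[4-(benzyloxy)phenyl]-4-hydroxyphenyl benzoate | O=C(Oc1c(OCc2ccccc2)c(-c2ccc(OCc3ccccc3)cc2)c(O)c(OCc2ccccc2)c1-c1ccc(OCc2ccccc2)cc1)c1ccccc1 | intermediate
7 | (R)-3-hydroxybutanoic acid | C[C@@H](O)CC(=O)O | starting material
8 | (R)-3-acetoxybutanoic acid | CC(=O)O[C@H](C)CC(=O)O | intermediate
9 | (R)-3-acetoxybutanoyl chloride (not isolated) | CC(=O)O[C@H](C)CC(=O)Cl | intermediate
10 | 4-(benzoyloxy)-2,5-bis(benzyloxy)-3,6-bis[4-(benzyloxy)phenyl]phenyl (R)-3-acetoxybutanoate | CC(=O)O[C@H](C)CC(=O)Oc1c(OCc2ccccc2)c(-c2ccc(OCc3ccccc3)cc2)c(OC(=O)c2ccccc2)c(OCc2ccccc2)c1-c1ccc(OCc2ccccc2)cc1 | intermediate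
11 | 4-(benzoyloxy)-2,5-dihydroxy-3,6-bis(4-hydroxyphenyl)phenyl (R)-3-acetoxybutanoate | CC(=O)O[C@H](C)CC(=O)Oc1c(O)c(-c2ccc(O)cc2)c(OC(=O)c2ccccc2)c(O)c1-c1ccc(O)cc1 | target

**Totals**
Total step count: 6. Longest linear sequence: 5 (steps 1, 2, 3, 5, 6 from bromanil); step 4 makes the side-chain acid.

**Three steps most likely to fail**

Step 1. Benzyl oxide may reduce bromanil by hydride transfer or over-substitute. The fallback puts the benzyl groups on after the coupling. It sets out from 1: NaOMe in MeOH at 0 °C gives 2,5-dibromo-3,6-dimethoxy-1,4-benzoquinone F1. Double Suzuki–Miyaura coupling of F1 with 3 (PdCl2(dppf), K2CO3, dioxane, 90 °C) gives 2,5-bis[4-(benzyloxy)phenyl]-3,6-dimethoxy-1,4-benzoquinone F2. Aqueous NaOH in dioxane at 80 °C, then acidification, hydrolyses the two vinylogous methyl esters to 2,5-bis[4-(benzyloxy)phenyl]-3,6-dihydroxy-1,4-benzoquinone F3, leaving the aryl benzyl ethers intact. O-benzylation with BnBr and K2CO3 in DMF comes back to the route at 4.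

Step 2. The quinone may oxidise the catalyst or the boronic acid, or lose a benzyloxy group to the base. The fallback does the coupling at the arene oxidation level. It sets out from 2: Na2S2O4 in EtOAc/H2O gives 2,5-bis(benzyloxy)-3,6-dibromobenzene-1,4-diol F4. MOMCl and iPr2NEt in CH2Cl2 give 1,4-bis(benzyloxy)-2,5-dibromo-3,6-bis(methoxymethoxy)benzene F5. Coupling with 3 (Pd(OAc)2, SPhos, K3PO4, toluene/H2O, 100 °C) gives 1,4-bis(benzyloxy)-2,5-bis[4-(benzyloxy)phenyl]-3,6-bis(methoxymethoxy)benzene F6. HCl in MeOH/THF at 40 °C removes both MOM groups and comes back to the route at 5, which is benzoylated as in the second half of step 3; quinone 4 is bypassed.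

Step 5. The β-acetoxy acid chloride may lose acetic acid to give the crotonate, and the phenol is hindered. The fallback installs the acetate only after the aryl ester bond exists. It sets out from 7 and joins 6: TBSCl (2.2 eq) and imidazole in DMF give tert-butyldimethylsilyl (R)-3-[(tert-butyldimethylsilyl)oxy]butanoate F7. (COCl)2 with catalytic DMF in CH2Cl2 converts the silyl ester directly into (R)-3-[(tert-butyldimethylsilyl)oxy]butanoyl chloride F8. Acylation of 6 (pyridine, DMAP cat., CH2Cl2) gives 4-(benzoyloxy)-2,5-bis(benzyloxy)-3,6-bis[4-(benzyloxy)phenyl]phenyl (R)-3-[(tert-butyldimethylsilyl)oxy]butanoate F9. HF·pyridine in THF gives 4-(benzoyloxy)-2,5-bis(benzyloxy)-3,6-bis[4-(benzyloxy)phenyl]phenyl (R)-3-hydroxybutanoate F10. Ac2O in pyridine comes back to the route at 10.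

**Further compounds**
F1 | step 1 | 2,5-dibromo-3,6-dimethoxy-1,4-benzoquinone | COC1=C(Br)C(=O)C(OC)=C(Br)C1=O
F2 | step 1 | 2,5-bis[4-(benzyloxy)phenyl]-3,6-dimethoxy-1,4-benzoquinone | COC1=C(c2ccc(OCc3ccccc3)cc2)C(=O)C(OC)=C(c2ccc(OCc3ccccc3)cc2)C1=O
F3 | step 1 | 2,5-bis[4-(benzyloxy)phenyl]-3,6-dihydroxy-1,4-benzoquinone | OC1=C(c2ccc(OCc3ccccc3)cc2)C(=O)C(O)=C(c2ccc(OCc3ccccc3)cc2)C1=O
F4 | step 2 | 2,5-bis(benzyloxy)-3,6-dibromobenzene-1,4-diol | Oc1c(OCc2ccccc2)c(Br)c(O)c(OCc2ccccc2)c1Br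
F5 | step 2 | 1,4-bis(benzyloxy)-2,5-dibromo-3,6-bis(methoxymethoxy)benzene | COCOc1c(OCc2ccccc2)c(Br)c(OCOC)c(OCc2ccccc2)c1Br
F6 | step 2 | 1,4-bis(benzyloxy)-2,5-bis[4-(benzyloxy)phenyl]-3,6-bis(methoxymethoxy)benzene | COCOc1c(OCc2ccccc2)c(-c2ccc(OCc3ccccc3)cc2)c(OCOC)c(OCc2ccccc2)c1-c1ccc(OCc2ccccc2)cc1
F7 | step 5 | tert-butyldimethylsilyl (R)-3-[(tert-butyldimethylsilyl)oxy]butanoate | C[C@@H](O[Si](C)(C)C(C)(C)C)CC(=O)O[Si](C)(C)C(C)(C)C
F8 | step 5 | (R)-3-[(tert-butyldimethylsilyl)oxy]butanoyl chloride | C[C@@H](O[Si](C)(C)C(C)(C)C)CC(=O)Cl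
F9 | step 5 | 4-(benzoyloxy)-2,5-bis(benzyloxy)-3,6-bis[4-(benzyloxy)phenyl]phenyl (R)-3-[(tert-butyldimethylsilyl)oxy]butanoate | C[C@@H](O[Si](C)(C)C(C)(C)C)CC(=O)Oc1c(OCc2ccccc2)c(-c2ccc(OCc3ccccc3)cc2)c(OC(=O)c2ccccc2)c(OCc2ccccc2)c1-c1ccc(OCc2ccccc2)cc1
F10 | step 5 | 4-(benzoyloxy)-2,5-bis(benzyloxy)-3,6-bis[4-(benzyloxy)phenyl]phenyl (R)-3-hydroxybutanoate | C[C@@H](O)CC(=O)Oc1c(OCc2ccccc2)c(-c2ccc(OCc3ccccc3)cc2)c(OC(=O)c2ccccc2)c(OCc2ccccc2)c1-c1ccc(OCc2ccccc2)cc1
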